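## The problem

1. With C1 as the lactone carbonyl and the main chain numbered on to C22, target 25 is a 1,2-dioxane (O1, O2, C3, C4, C5, C6). It is cis-fused along C3–C4 to a γ-lactone (C1, C2, C3, C4 and the oxygen on C4), and C6 bears a methyl group and a chain (C7–C22) ending in a 15E,17E,19E triene.
2. The SMILES reads 3S,4S,6S. The lactone oxygen on C4, C2 on C3 and the methyl group on C6 stand on one face of the dioxane; the C4 methyl group and the chain stand on the other.
3. C3 is not an independent problem: a peroxide oxygen tethered through C5 reaches C3 of a butenolide only on the face that carries C5, so C4 controls C3.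
4. C6 is the hard centre. It is quaternary, bound to O1 and cut off from C4 by C5H2, and its two open ligands, CH3 and CH2R, are almost equal in size.
5. A planar radical or cation at C6 that already holds both groups, or any equilibration, therefore gives both epimers.
6. The O–O bond excludes low-valent metals, hydrides, stoichiometric phosphines and hard carbanions. C2–H is acidic and β to O2, so strong base opens the ring by E1cB. The triene does not survive ozone, singlet oxygen, peroxyl radical chains or Lewis acids.
7. The enabling feature is the C6–O1 bond inside the dioxane ring together with the lactone ring fused at C3–C4. C6 can be ionised to a ring peroxycarbenium ion (C6=O1+–O2), the fused lactone fixes its half-chair with the C4–O bond pseudoaxial, and in 25 the C6 methyl group is axial and syn to that oxygen, which is the place an axially attacking nucleophile takes.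
8. Hence the methyl group, not the chain and not the oxygen, should be the last ligand to reach C6.

## Retrosynthesis

**C15=C16 (25 ⇒ 19 + 23).**
- The triene is cut at its inner double bond into aldehyde 19 and dienyl phosphonate 23, used as its anion 24.
- The neighbouring C16–C17 cut would need an alkenyl halide or boronate on the peroxide, and their usual sources from an aldehyde use Cr(II) or hydrometalation.
- The cut removes the one group that is incompatible with every peroxide-forming step.
- The forward reaction must be E-selective, and the anion must add to the aldehyde faster than it deprotonates C2.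
- Aldehyde 19 goes back by two functional-group steps through alcohol 18 to silyl ether 17.

**C6–CH3 (17 ⇒ 16 ⇒ 15).**
- The methyl group is removed as a nucleophile, leaving peroxycarbenium ion 16 and, behind it, peroxyketal 15 with an alkoxy leaving group at C6.
- Cutting C6–O1 or C6–C7 instead leaves CH3 and CH2R to be told apart by size. This cut distinguishes them by order of arrival.
- Peroxyketal 15 needs no control at C6, because both epimers give the same ion. That removes the hardest stereocentre from everything before it.
- The forward reaction must ionise only the exocyclic C–O bond and deliver methyl axially.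

**C3–O2 (15 ⇒ 14).**
- The dioxane is opened to hydroperoxy ketal 14, which carries a butenolide.
- This is the only ring bond whose closure is guided by C4, and it sets C3 at no extra cost.
- The forward reaction is a 6-exo oxa-Michael addition.

**C6(OO)(OR) ⇒ C6=CH2 (14 ⇒ 13 ⇒ 12).**
- The hydroperoxy ketal is the alcohol adduct of carbonyl oxide 13, and 13 is the ozonolysis fragment of the 1,1-disubstituted alkene 12.
- Ozone supplies both peroxide oxygens and removes the carbon that later returns as methyl.
- The forward step must spare the electron-poor butenolide alkene, and the primary ozonide must split towards the ketone oxide.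

**Butenolide (12 ⇒ 11 ⇒ 10 ⇒ 9).**
- C2=C3 and the lactone C–O bond are cut to α-hydroxy aldehyde 10, which has no α-hydrogen, by way of Z-enoate 11.
- Aldehyde 10 comes from diol 9.
- A γ-alkylation of a butenolide dienolate would be shorter, but it lacks a reliable enantioselective form for a simple 2-alkylallyl group.

**C5–C6 (9 ⇒ 7 + 8, from 5 and 6).**
- The diol is cut at the epoxide-opening retron into alkenylmagnesium reagent 7 (from bromide 5) and the alkoxide 8 of (R)-2-methylglycidol 6.
- C4 is bought, not made, and no later step touches it.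

**Small pieces.**
- Bromide 5 comes from Grignard reagent 4 (from 2, from bromo alcohol 1) and 2,3-dibromopropene 3.
- Phosphonate 23 comes from dienal 20 through alcohol 21 and bromide 22.

## Roads not taken

**Alternative 1 (the obvious one).**
- Cut: C6–O1 and C3–O2.
- Forward key step: cobalt-catalysed Mukaiyama–Isayama hydroperoxysilylation of alkene 12 (O2, Et3SiH) to silyl peroxide A1, then desilylation and oxa-Michael closure.
- Weakness: oxygen is captured by a planar tertiary radical at C6 whose CH3 and CH2R ligands are indistinguishable, so 17 must form together with its C6 epimer A2.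
- No change of catalyst can address this, because the bias is missing in the substrate.
- The chosen plan starts from the same alkene 12, costs one more step, and makes C6 a controlled centre.

**Alternative 2.**
- Cut: both C–O bonds of the peroxide at once.
- Forward key step: singlet-oxygen [4+2] addition to diene acid A3 gives dihydrodioxine acid A4, followed by iodolactonisation and radical deiodination.
- Strength: diene geometry encodes C3 against C6.
- Weaknesses: the relative configuration of 25 needs the 5Z isomer, which places the long chain inside the s-cis diene. This disfavours the reactive conformer and leaves the ene reaction at five allylic positions to compete.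
- Nothing controls the diene face, so A4 is racemic, and a geometrically pure trisubstituted Z,E-diene is itself a multi-step problem.

**Alternative 3.**
- Cut: C6–O1 with inversion.
- Forward key step: Lewis acid-mediated opening of enantiopure oxetane A5 by H2O2 at its tertiary carbon to hydroperoxy alcohol A6, then oxa-Michael closure.
- Weaknesses: a second, independent asymmetric operation is needed for C6, and substitution at a tertiary carbon leaks through the carbocation.
- The chain must then be grown from the C8 hydroxyl group by sp3–sp3 bond formation in the presence of the peroxide.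
- The chosen plan derives C6 from C4 and carries the whole saturated chain from the start.

Key step: step 8

Assumption: (R)-2-methylglycidol 6 is taken as a commercial compound; it is also the one-step Sharpless epoxidation product of 2-methylprop-2-en-1-ol.

## Steps

Step 1
Reactants: 1 8-bromooctan-1-ol
Product: 2 [(8-bromooctyl)oxy](tert-butyl)diphenylsilane
Conditions: TBDPSCl, imidazole, CH2Cl2, 0 °C → rt
Reagents that add atoms: tert-butyl(chloro)diphenylsilane, CC(C)(C)[Si](Cl)(c1ccccc1)c1ccccc1
Why: Standard silylation of a primary alcohol. TBDPS is chosen because it must outlast two Grignard formations, ozone, an amine and a Ti(IV) Lewis acid and then leave with fluoride under nearly neutral conditions.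

Step 2
Reactants: 2 [(8-bromooctyl)oxy](tert-butyl)diphenylsilane; 3 2,3-dibromoprop-1-ene
Product: 5 [(10-bromoundec-10-en-1-yl)oxy](tert-butyl)diphenylsilane, via alkylmagnesium bromide 4 (not isolated)
Conditions: Mg, THF, 40 °C; then 3, CuI (5 mol %), 0 °C → rt
Reagents that add atoms: none
Why: Grignard formation and copper-assisted allylic substitution on 2,3-dibromopropene, a standard route to 2-bromo-1-alkenes. Only the allylic bromide reacts, which forms C7–C8 and leaves the vinylic bromide at C6.

Step 3
Reactants: 5 [(10-bromoundec-10-en-1-yl)oxy](tert-butyl)diphenylsilane; 6 (R)-(2-methyloxiran-2-yl)methanol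
Product: 9 (2S)-13-[(tert-butyldiphenylsilyl)oxy]-2-methyl-4-methylidenetridecane-1,2-diol, via alkenylmagnesium bromide 7 (not isolated), via chloromagnesium alkoxide 8 (not isolated)
Conditions: 5, Mg, THF, 45 °C; 6, MeMgCl (1 equiv), THF, −30 °C; combine, CuI (10 mol %), −30 → 0 °C; aqueous work-up
Reagents that add atoms: none
Why: Copper-catalysed SN2 opening of a 2,2-disubstituted epoxide at its CH2 group forms C5–C6 without touching C4, whose configuration comes from 6. A Payne rearrangement of alkoxide 8 is degenerate and returns the same enantiomer, so no protecting group is needed.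

Step 4
Reactants: 9 (2S)-13-[(tert-butyldiphenylsilyl)oxy]-2-methyl-4-methylidenetridecane-1,2-diol
Product: 10 (2S)-13-[(tert-butyldiphenylsilyl)oxy]-2-hydroxy-2-methyl-4-methylidenetridecanal
Conditions: TEMPO (10 mol %), PhI(OAc)2, CH2Cl2, rt
Reagents that add atoms: none
Why: Oxoammonium oxidation takes the primary alcohol and leaves the tertiary one and the alkene alone. The aldehyde has no α-hydrogen and cannot epimerise.

Step 5
Reactants: 10 (2S)-13-[(tert-butyldiphenylsilyl)oxy]-2-hydroxy-2-methyl-4-methylidenetridecanal
Product: 12 (5S)-5-{11-[(tert-butyldiphenylsilyl)oxy]-2-methylideneundecyl}-5-methylfuran-2(5H)-one, via Z-enoate 11 (not isolated)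
Conditions: (CF3CH2O)2P(O)CH2CO2Me, KHMDS, 18-crown-6, THF, −78 °C; then CSA (cat.), CH2Cl2, rt
Reagents that add atoms: methyl bis(2,2,2-trifluoroethyl)phosphonoacetate, COC(=O)CP(=O)(OCC(F)(F)F)OCC(F)(F)F
Why: The Still–Gennari variant of the Horner–Wadsworth–Emmons reaction should give the Z-enoate, in which the tertiary hydroxyl group lies next to the ester and lactonises with loss of methanol. C4 is not involved.

Step 6
Reactants: 12 (5S)-5-{11-[(tert-butyldiphenylsilyl)oxy]-2-methylideneundecyl}-5-methylfuran-2(5H)-one
Product: 14 (5S)-5-{11-[(tert-butyldiphenylsilyl)oxy]-2-hydroperoxy-2-(2-methoxyethoxy)undecyl}-5-methylfuran-2(5H)-one (both C6 epimers), via carbonyl oxide 13 (not isolated)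
Conditions: O3, CH2Cl2/2-methoxyethanol 4:1, −78 °C, dye indicator; N2 purge, no reductant
Reagents that add atoms: ozone, [O-][O+]=O; 2-methoxyethanol, COCCO
Why: In Criegee ozonolysis, the primary ozonide of a 1,1-dialkyl alkene splits to the more substituted carbonyl oxide and formaldehyde, and the alcohol traps the oxide as a hydroperoxy ketal. The electron-poor butenolide alkene reacts far more slowly, and the configuration at C6 does not matter.

Step 7
Reactants: 14 (5S)-5-{11-[(tert-butyldiphenylsilyl)oxy]-2-hydroperoxy-2-(2-methoxyethoxy)undecyl}-5-methylfuran-2(5H)-one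
Product: 15 (4aS,7aS)-3-{9-[(tert-butyldiphenylsilyl)oxy]nonyl}-3-(2-methoxyethoxy)-4a-methyltetrahydrofuro[3,2-c][1,2]dioxin-6-one (3S,4S in chain numbering; both C6 epimers)
Conditions: Et2NH (20 mol %), CF3CH2OH, rt
Reagents that add atoms: none
Why: Two 6-exo-trig oxa-Michael additions are known reaction types: hydroperoxy ketals adding to unsaturated esters under amine catalysis in a fluorinated alcohol, and tertiary hydroperoxides adding to butenolides. O2 reaches C3 only on the face that bears C5, which sets C3 (S) and the cis fusion, and the acidic solvent protonates the enolate before it can collapse on the O–O bond.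

Step 8
Reactants: 15 (4aS,7aS)-3-{9-[(tert-butyldiphenylsilyl)oxy]nonyl}-3-(2-methoxyethoxy)-4a-methyltetrahydrofuro[3,2-c][1,2]dioxin-6-one
Product: 17 (3S,4aS,7aS)-3-{9-[(tert-butyldiphenylsilyl)oxy]nonyl}-3,4a-dimethyltetrahydrofuro[3,2-c][1,2]dioxin-6-one (3S,4S,6S in chain numbering), via peroxycarbenium ion 16 (not isolated)
Conditions: Me2Zn (1.5 equiv), TiCl4 (3 equiv), CH2Cl2, −78 °C; then 15, −78 → −40 °C; H2O
Reagents that add atoms: dimethylzinc, C[Zn]C
Why: Proposed new method: MeTiCl3 binds the 2-methoxyethoxy group of either C6 epimer of 15 as a five-membered chelate and removes it, so both epimers give the same planar peroxycarbenium ion 16 (C6=O1+–O2), which takes a methyl group from titanium at C6. The closest known reaction types are the TiCl4-, SnCl4- or TMSOTf-mediated substitution of 3-alkoxy-1,2-dioxanes and -dioxolanes by allylsilanes, silyl enol ethers and silyl ketene acetals through such ions, the SN1-type methylation of ketals and tertiary halides by methyltitanium chlorides, and the alkylaluminium substitution at the acetal carbon of trioxane lactol derivatives with the O–O bond left intact; only the σ-bound methyl donor on a peroxycarbenium ion is new. No ring is closed, and the one new stereocentre is C6. In 16 the atoms C5, C6, O1 and O2 lie in one plane and the cis-fused lactone allows two half-chairs, of which the one with the C4–O bond pseudoaxial and the C4 methyl group and C2 pseudoequatorial is favoured on steric and electrostatic grounds. Attack along the axial line that leads directly to a chair then comes from the face syn to the oxygen on C4, which places the new methyl group axial and the chain equatorial, as in 25. The other face would require a twist-boat, or the half-chair with the C4 methyl group pseudoaxial and 1,3-syn to the incoming reagent. The step needs exocyclic rather than ring C6–O ionisation, which the chelating leaving group secures, and attack at carbon rather than at the peroxide oxygens, the lactone or the silyl ether, which the low basicity of MeTiCl3 and the low temperature favour.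

Step 9
Reactants: 17 (3S,4aS,7aS)-3-{9-[(tert-butyldiphenylsilyl)oxy]nonyl}-3,4a-dimethyltetrahydrofuro[3,2-c][1,2]dioxin-6-one
Product: 18 (3S,4aS,7aS)-3-(9-hydroxynonyl)-3,4a-dimethyltetrahydrofuro[3,2-c][1,2]dioxin-6-one
Conditions: HF·pyridine, THF, 0 °C → rt
Reagents that add atoms: none
Why: Fluoride-driven desilylation in a weakly acidic medium. It avoids the basic conditions that would open the β-peroxy lactone.

Step 10
Reactants: 18 (3S,4aS,7aS)-3-(9-hydroxynonyl)-3,4a-dimethyltetrahydrofuro[3,2-c][1,2]dioxin-6-one
Product: 19 9-[(3S,4aS,7aS)-3,4a-dimethyl-6-oxotetrahydrofuro[3,2-c][1,2]dioxin-3-yl]nonanal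
Conditions: Dess–Martin periodinane, CH2Cl2, 0 °C → rt
Reagents that add atoms: none
Why: Dess–Martin oxidation is neutral to weakly acidic, non-reducing and metal-free, so dialkyl peroxides and lactones are left alone.

Step 11
Reactants: 20 (2E,4E)-hepta-2,4-dienal
Product: 21 (2E,4E)-hepta-2,4-dien-1-ol
Conditions: NaBH4, MeOH, 0 °C
Reagents that add atoms: none
Why: 1,2-Reduction of a conjugated aldehyde by borohydride. The double-bond geometry is kept.

Step 12
Reactants: 21 (2E,4E)-hepta-2,4-dien-1-ol
Product: 22 (2E,4E)-1-bromohepta-2,4-diene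
Conditions: PBr3 (0.4 equiv), Et2O, 0 °C
Reagents that add atoms: phosphorus tribromide, BrP(Br)Br
Why: Standard conversion of an allylic alcohol into the bromide. The primary, fully conjugated bromide is the stable regioisomer.

Step 13
Reactants: 22 (2E,4E)-1-bromohepta-2,4-diene
Product: 23 diethyl [(2E,4E)-hepta-2,4-dien-1-yl]phosphonate
Conditions: P(OEt)3, neat, 120 °C
Reagents that add atoms: triethyl phosphite, CCOP(OCC)OCC
Why: Michaelis–Arbuzov reaction of a primary allylic bromide.

Step 14
Reactants: 19 9-[(3S,4aS,7aS)-3,4a-dimethyl-6-oxotetrahydrofuro[3,2-c][1,2]dioxin-3-yl]nonanal; 23 diethyl [(2E,4E)-hepta-2,4-dien-1-yl]phosphonate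
Product: 25 (3S,4aS,7aS)-3-[(9E,11E,13E)-hexadeca-9,11,13-trien-1-yl]-3,4a-dimethyltetrahydrofuro[3,2-c][1,2]dioxin-6-one, via lithiated phosphonate 24 (not isolated)
Conditions: 23 (1.3 equiv), n-BuLi (1.2 equiv), THF/DMPU, −78 °C; then 19, −78 → 0 °C
Reagents that add atoms: none
Why: The Horner–Wadsworth–Emmons reaction of an allylic phosphonate anion with an aliphatic aldehyde should favour the E alkene and keeps the two existing E bonds. The base is used in deficit to the phosphonate, and addition to the aldehyde at −78 °C should outrun deprotonation at C2.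

## Compound list

1 | 8-bromooctan-1-ol | OCCCCCCCCBr | starting material
2 | [(8-bromooctyl)oxy](tert-butyl)diphenylsilane | BrCCCCCCCCO[Si](c3ccccc3)(c4ccccc4)C(C)(C)C | intermediate
3 | 2,3-dibromoprop-1-ene | C=C(Br)CBr | starting material
4 | {8-[(tert-butyldiphenylsilyl)oxy]octyl}magnesium bromide | Br[Mg]CCCCCCCCO[Si](c3ccccc3)(c4ccccc4)C(C)(C)C | intermediate
5 | [(10-bromoundec-10-en-1-yl)oxy](tert-butyl)diphenylsilane | C=C(Br)CCCCCCCCCO[Si](c3ccccc3)(c4ccccc4)C(C)(C)C | intermediate
6 | (R)-(2-methyloxiran-2-yl)methanol, (R)-2-methylglycidol | OC[C@]1(C)CO1 | starting material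
7 | {11-[(tert-butyldiphenylsilyl)oxy]undec-1-en-2-yl}magnesium bromide | C=C([Mg]Br)CCCCCCCCCO[Si](c3ccccc3)(c4ccccc4)C(C)(C)C | intermediate
8 | chloromagnesium (R)-(2-methyloxiran-2-yl)methoxide | Cl[Mg]OC[C@]1(C)CO1 | intermediate
9 | (2S)-13-[(tert-butyldiphenylsilyl)oxy]-2-methyl-4-methylidenetridecane-1,2-diol | OC[C@@](C)(O)CC(=C)CCCCCCCCCO[Si](c3ccccc3)(c4ccccc4)C(C)(C)C | intermediate
10 | (2S)-13-[(tert-butyldiphenylsilyl)oxy]-2-hydroxy-2-methyl-4-methylidenetridecanal | O=C[C@@](C)(O)CC(=C)CCCCCCCCCO[Si](c3ccccc3)(c4ccccc4)C(C)(C)C | intermediate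
11 | methyl (2Z,4S)-15-[(tert-butyldiphenylsilyl)oxy]-4-hydroxy-4-methyl-6-methylidenepentadec-2-enoate | COC(=O)/C=C\[C@@](C)(O)CC(=C)CCCCCCCCCO[Si](c3ccccc3)(c4ccccc4)C(C)(C)C | intermediate
12 | (5S)-5-{11-[(tert-butyldiphenylsilyl)oxy]-2-methylideneundecyl}-5-methylfuran-2(5H)-one | C=C(CCCCCCCCCO[Si](c3ccccc3)(c4ccccc4)C(C)(C)C)C[C@]1(C)OC(=O)C=C1 | intermediate
13 | carbonyl oxide at C6 of the butenolide | [O-][O+]=C(CCCCCCCCCO[Si](c3ccccc3)(c4ccccc4)C(C)(C)C)C[C@]1(C)OC(=O)C=C1 | intermediate
14 | (5S)-5-{11-[(tert-butyldiphenylsilyl)oxy]-2-hydroperoxy-2-(2-methoxyethoxy)undecyl}-5-methylfuran-2(5H)-one, both C6 epimers | COCCOC(OO)(CCCCCCCCCO[Si](c3ccccc3)(c4ccccc4)C(C)(C)C)C[C@]1(C)OC(=O)C=C1 | intermediate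
15 | (4aS,7aS)-3-{9-[(tert-butyldiphenylsilyl)oxy]nonyl}-3-(2-methoxyethoxy)-4a-methyltetrahydrofuro[3,2-c][1,2]dioxin-6-one, both C6 epimers | COCCOC1(CCCCCCCCCO[Si](c3ccccc3)(c4ccccc4)C(C)(C)C)C[C@]2(C)OC(=O)C[C@@H]2OO1 | intermediate
16 | bicyclic peroxycarbenium ion (C6=O1+) | CC(C)(C)[Si](c3ccccc3)(c4ccccc4)OCCCCCCCCCC1=[O+]O[C@H]2CC(=O)O[C@@]2(C)C1 | intermediate
17 | (3S,4aS,7aS)-3-{9-[(tert-butyldiphenylsilyl)oxy]nonyl}-3,4a-dimethyltetrahydrofuro[3,2-c][1,2]dioxin-6-one | CC(C)(C)[Si](c3ccccc3)(c4ccccc4)OCCCCCCCCC[C@@]1(C)C[C@]2(C)OC(=O)C[C@@H]2OO1 | intermediate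
18 | (3S,4aS,7aS)-3-(9-hydroxynonyl)-3,4a-dimethyltetrahydrofuro[3,2-c][1,2]dioxin-6-one | OCCCCCCCCC[C@@]1(C)C[C@]2(C)OC(=O)C[C@@H]2OO1 | intermediate
19 | 9-[(3S,4aS,7aS)-3,4a-dimethyl-6-oxotetrahydrofuro[3,2-c][1,2]dioxin-3-yl]nonanal | O=CCCCCCCCC[C@@]1(C)C[C@]2(C)OC(=O)C[C@@H]2OO1 | intermediate
20 | (2E,4E)-hepta-2,4-dienal | CC/C=C/C=C/C=O | starting material
21 | (2E,4E)-hepta-2,4-dien-1-ol | CC/C=C/C=C/CO | intermediate
22 | (2E,4E)-1-bromohepta-2,4-diene | CC/C=C/C=C/CBr | intermediate
23 | diethyl [(2E,4E)-hepta-2,4-dien-1-yl]phosphonate | CC/C=C/C=C/CP(=O)(OCC)OCC | intermediate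
24 | lithiated diethyl [(2E,4E)-hepta-2,4-dien-1-yl]phosphonate | [Li+].CC/C=C/C=C/[CH-]P(=O)(OCC)OCC | intermediate
25 | (3S,4aS,7aS)-3-[(9E,11E,13E)-hexadeca-9,11,13-trien-1-yl]-3,4a-dimethyltetrahydrofuro[3,2-c][1,2]dioxin-6-one | CC/C=C/C=C/C=C/CCCCCCCC[C@@]1(C)C[C@]2(C)OC(=O)C[C@@H]2OO1 | target

## Step count and least certain steps

Total steps: 14. Longest linear sequence: 11 (steps 1–10 and 14).

**Step 8 (key step, proposed new method).** Three processes are the most likely to interfere:
- Ionisation may occur at the ring C6–O1 bond, followed by irreversible methyl capture of the open oxocarbenium ion. A σ-organometallic traps cations faster than the π-nucleophiles used so far, so ring re-closure may not keep pace.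
- Methyl may transfer to a peroxide oxygen, or the Lewis acid may induce O–O heterolysis with a 1,2-shift.
- Facial selectivity may erode if transfer happens within the contact ion pair on the face just vacated.

The fallback uses known chemistry, sets out from 15 and returns at 17. The ion 16 is kept but is met by a nucleophile of the proven class. The tert-butyldimethylsilyl ketene acetal of tert-butyl acetate with SnCl4 or TiCl4 at −78 °C should give the tert-butyl ester F1 with the acetate arm in the axial place. Trifluoroacetic acid frees the acid F2. DCC and N-hydroxypyridine-2-thione give the thiohydroxamate ester F3. Photolysis with tert-butyl thiol (Barton reductive decarboxylation) cuts the arm back to the C6 methyl group of 17.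

**Step 6.** Three things may go wrong:
- Ozone may over-oxidise the butenolide alkene.
- The primary ozonide may split towards formaldehyde oxide.
- The carbonyl oxide may be captured by a carbonyl group instead of the alcohol.

All three are matters of relative rate that the substrate controls only in part. The fallback sets out from 12 and returns at 14, and takes the O–O unit from H2O2 instead of ozone. Lemieux–Johnson cleavage (OsO4 cat., NaIO4) gives the ketone F4. Acid-catalysed perketalisation with urea–H2O2 and Sc(OTf)3 in 2-methoxyethanol then gives 14.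

**Step 5.** Z-selectivity may be lost on the hindered α-quaternary aldehyde, and an E ester cannot lactonise. A base-induced α-ketol shift of the free hydroxy aldehyde is also possible. The fallback sets out from 10 and returns at 12, and fixes the ring alkene geometry by ring closure. Wittig methylenation gives the tertiary allylic alcohol F5, and acylation with acryloyl chloride gives the acrylate F6. Ring-closing metathesis (Grubbs II catalyst) should engage the vinyl and acrylate groups, close the five-membered ring, and leave the slower 1,1-disubstituted alkene untouched.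

**Step 14.** The anion may deprotonate C2 and cause E1cB opening of the dioxane, and E-selectivity at C15=C16 may be incomplete. Both follow from using a basic, semi-stabilised carbanion on this substrate. The fallback sets out from 19 and returns at 25, and moves the bond formation to C16–C17 under nearly neutral, stereoretentive conditions. Methylenation at −78 °C gives the terminal alkene F7. Cross-metathesis with vinylboronic acid pinacol ester gives the E-alkenylboronate F8. Suzuki–Miyaura coupling (Pd catalyst, K3PO4, rt) with (1E,3E)-1-iodohexa-1,3-diene F9, made apart from the peroxide by Takai iodo-olefination of (E)-pent-2-enal, gives 25.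

## Further compounds

F1 | step 8 | tert-butyl ester with a CH2CO2tBu arm in place of the C6 methyl group of 17 (axial, syn to the oxygen on C4) | CC(C)(C)[Si](c3ccccc3)(c4ccccc4)OCCCCCCCCC[C@@]1(CC(=O)OC(C)(C)C)C[C@]2(C)OC(=O)C[C@@H]2OO1
F2 | step 8 | carboxylic acid from F1 | CC(C)(C)[Si](c3ccccc3)(c4ccccc4)OCCCCCCCCC[C@@]1(CC(=O)O)C[C@]2(C)OC(=O)C[C@@H]2OO1
F3 | step 8 | N-acyloxypyridine-2-thione (Barton ester) of F2 | CC(C)(C)[Si](c3ccccc3)(c4ccccc4)OCCCCCCCCC[C@@]1(CC(=O)ON5C=CC=CC5=S)C[C@]2(C)OC(=O)C[C@@H]2OO1
F4 | step 6 | (5S)-5-{11-[(tert-butyldiphenylsilyl)oxy]-2-oxoundecyl}-5-methylfuran-2(5H)-one | O=C(CCCCCCCCCO[Si](c3ccccc3)(c4ccccc4)C(C)(C)C)C[C@]1(C)OC(=O)C=C1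
F5 | step 5 | (3S)-14-[(tert-butyldiphenylsilyl)oxy]-3-methyl-5-methylidenetetradec-1-en-3-ol | C=C[C@@](C)(O)CC(=C)CCCCCCCCCO[Si](c3ccccc3)(c4ccccc4)C(C)(C)C
F6 | step 5 | acrylate ester of F5 | C=C[C@@](C)(OC(=O)C=C)CC(=C)CCCCCCCCCO[Si](c3ccccc3)(c4ccccc4)C(C)(C)C
F7 | step 14 | (3S,4aS,7aS)-3-(dec-9-en-1-yl)-3,4a-dimethyltetrahydrofuro[3,2-c][1,2]dioxin-6-one | C=CCCCCCCCC[C@@]1(C)C[C@]2(C)OC(=O)C[C@@H]2OO1
F8 | step 14 | (E)-alkenylboronic acid pinacol ester from F7 | CC1(C)OB(/C=C/CCCCCCCC[C@@]2(C)C[C@]3(C)OC(=O)C[C@@H]3OO2)OC1(C)C
F9 | step 14 | (1E,3E)-1-iodohexa-1,3-diene | CC/C=C/C=C/I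
A1 | alternative 1 | triethylsilyl peroxide from 12, both C6 epimers | CC[Si](CC)(CC)OOC(C)(CCCCCCCCCO[Si](c3ccccc3)(c4ccccc4)C(C)(C)C)C[C@]1(C)OC(=O)C=C1
A2 | alternative 1 | C6 epimer of 17 | CC(C)(C)[Si](c3ccccc3)(c4ccccc4)OCCCCCCCCC[C@]1(C)C[C@]2(C)OC(=O)C[C@@H]2OO1
A3 | alternative 2 | (3E,5Z)-15-[(tert-butyldiphenylsilyl)oxy]-4,6-dimethylpentadeca-3,5-dienoic acid | OC(=O)C/C=C(\C)/C=C(/C)\CCCCCCCCCO[Si](c3ccccc3)(c4ccccc4)C(C)(C)C
A4 | alternative 2 | 3,6-dihydro-1,2-dioxine-3-acetic acid (would form as the racemate; the enantiomer matching 25 is drawn) | CC(C)(C)[Si](c3ccccc3)(c4ccccc4)OCCCCCCCCC[C@@]1(C)C=C(C)[C@H](CC(=O)O)OO1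
A5 | alternative 3 | (5S)-5-methyl-5-[(2-methyloxetan-2-yl)methyl]furan-2(5H)-one with C6 configured for inversion | C1CO[C@@]1(C)C[C@]2(C)OC(=O)C=C2
A6 | alternative 3 | (5S)-5-(2-hydroperoxy-4-hydroxy-2-methylbutyl)-5-methylfuran-2(5H)-one with C6 as in 25 | OCC[C@](C)(OO)C[C@]1(C)OC(=O)C=C1
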